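**Retrosynthetic overview**
1. Target triacid ⇐ its trimethyl ester ⇐ 15-oxo-16-ene ⇐ 15-deoxy triester: the C15 oxygen comes from SeO2 allylic oxidation, its configuration from exo-face hydride reduction of the enone; the esters are cleaved last.
2. 15-Deoxy triester ⇐ Δ5-enoate (conjugate reduction sets C5 and C6, methylation sets C4) ⇐ ring A, closed by C10 alkylation and then the new step, a palladium-catalysed zinc ester enolate/enol triflate coupling that makes C4–C5.
3. Ring B ⇐ Dieckmann condensation of a malonate/acetate triester on the C/D bicycle.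
4. Ring D and quaternary C8 ⇐ intramolecular allylzinc conjugate addition to an alkylidene malonate on ring C.
5. Ring C ⇐ cyclohex-2-en-1-one (α′-alkylation; Rh/(R)-BINAP-catalysed asymmetric conjugate addition sets C13). Ring order: C, D, B, A.

Assumption: carbon labels C1–C20 follow gibberellane numbering of the target; at C15, exo means the face of the C15–C16 bridge turned toward C14 and C6, endo the face turned toward C9 and C11, and the target SMILES carries the 15-hydroxyl endo (15β in gibberellin usage); stereochemical outcomes are predictions by analogy and conformational reasoning, not measurements.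

**Step 1**
Reactants: 1 cyclohex-2-en-1-one; 2 methyl bromoacetate
Product: 4 methyl 2-(2-oxocyclohex-3-en-1-yl)acetate (racemic), via lithium cyclohexa-1,5-dien-1-olate 3 (not isolated)
Conditions: LDA (1.05 equiv), THF, −78 °C; then 2, DMPU, −78 → −30 °C
Reagents that add atoms: methyl bromoacetate (2), COC(=O)CBr
Why: Kinetic α′-deprotonation gives the cross-conjugated lithium dienolate, which is C-alkylated by the α-halo ester (enolate SN2 alkylation); the new centre (C9) is racemic here and is corrected in step 2.

**Step 2**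
Reactants: 4 methyl 2-(2-oxocyclohex-3-en-1-yl)acetate (racemic); 5 potassium trifluoro(prop-1-en-2-yl)borate
Product: 7 methyl 2-[(1S,4R)-2-oxo-4-(prop-1-en-2-yl)cyclohexyl]acetate (trans isomer), via cis C9 epimer 6 (not isolated)
Conditions: [Rh(cod)2]PF6 (3 mol %), (R)-BINAP (3.3 mol %), toluene–H2O (4:1), 100 °C; then DBU (0.2 equiv), CH2Cl2, 25 °C
Reagents that add atoms: potassium trifluoro(prop-1-en-2-yl)borate (5), [K+].C=C(C)[B-](F)(F)F
Why: Hayashi–Miyaura asymmetric conjugate addition: the (R)-BINAP–rhodium alkenyl species selects one enone face regardless of the remote C9 centre and sets C13 as R (high ee expected by analogy with 3-substituted cyclohexanones), and base epimerisation at the ketone α-carbon C9 then funnels both diastereomers to the diequatorial trans isomer (about 9:1 expected).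

**Step 3**
Reactants: 7 methyl 2-[(1S,4R)-2-oxo-4-(prop-1-en-2-yl)cyclohexyl]acetate; 8 dimethyl malonate
Product: 9 dimethyl 2-[(2S,5R)-2-(2-methoxy-2-oxoethyl)-5-(prop-1-en-2-yl)cyclohexylidene]propanedioate
Conditions: TiCl4 (2 equiv), pyridine (4 equiv), THF, 0 → 25 °C
Reagents that add atoms: dimethyl malonate (8), COC(=O)CC(=O)OC
Why: Knoevenagel condensation under Lehnert conditions: the titanium malonate enolate adds to the ketone and the aldolate eliminates toward the acidic malonate C–H, giving the conjugated alkylidene malonate that makes C8 an acceptor; no stereocentre is formed.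

**Step 4**
Reactants: 9 dimethyl 2-[(2S,5R)-2-(2-methoxy-2-oxoethyl)-5-(prop-1-en-2-yl)cyclohexylidene]propanedioate
Product: 10 dimethyl 2-[(2S,5R)-5-(3-chloroprop-1-en-2-yl)-2-(2-methoxy-2-oxoethyl)cyclohexylidene]propanedioate
Conditions: Ca(OCl)2, CO2 (dry ice), CH2Cl2–H2O, 0 °C
Reagents that add atoms: calcium hypochlorite, [Ca+2].[O-]Cl.[O-]Cl
Why: Ene-type allylic chlorination by HOCl attacks only the electron-rich isopropenyl group (the alkylidene malonate is electron-poor) and shifts the double bond to give the 2-(chloromethyl)allyl unit.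

**Step 5**
Reactants: 10 dimethyl 2-[(2S,5R)-5-(3-chloroprop-1-en-2-yl)-2-(2-methoxy-2-oxoethyl)cyclohexylidene]propanedioate
Product: 12 dimethyl 2-[(1R,2S,5R)-2-(2-methoxy-2-oxoethyl)-6-methylidenebicyclo[3.2.1]octan-1-yl]propanedioate, via allylzinc chloride 11 (not isolated)
Conditions: Zn dust (activated), THF–sat. aq. NH4Cl (2:1), 25 °C
Reagents that add atoms: none
Why: Barbier-type zinc allylation run as an intramolecular 1,4-addition to the alkylidene malonate closes ring D, leaves the exocyclic methylene and creates quaternary C8; the bridge can only form on the ring face carrying the axial C13 side chain, and the reacting conformer has the C9 side chain axial on the other face (relief of A(1,3) strain), so H-9 ends up cis to the C15 bridge.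

**Step 6**
Reactants: 12 dimethyl 2-[(1R,2S,5R)-2-(2-methoxy-2-oxoethyl)-6-methylidenebicyclo[3.2.1]octan-1-yl]propanedioate
Product: 13 dimethyl 9-methylidene-3-oxotricyclo[6.2.1.0(1,5)]undecane-2,4-dicarboxylate (C6 and C10 epimeric or enolised)
Conditions: NaOMe (1.5 equiv), MeOH–toluene, 80 °C; then cold 1 M HCl
Reagents that add atoms: none
Why: Dieckmann condensation under thermodynamic control: attack of the C10 ester enolate on a malonate carbonyl gives the cis-fused cyclopentanone, which has acidic 1,3-dicarbonyl C–H bonds on both sides and is removed as its enolate, whereas closure of the malonate carbanion onto the C20 ester is reversible.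

**Step 7**
Reactants: 13 dimethyl 9-methylidene-3-oxotricyclo[6.2.1.0(1,5)]undecane-2,4-dicarboxylate; 14 methyl 5-bromopentanoate
Product: 15 dimethyl 4-(5-methoxy-5-oxopentyl)-9-methylidene-3-oxotricyclo[6.2.1.0(1,5)]undecane-2,4-dicarboxylate (chain on C10 cis to H-9; C6 epimeric)
Conditions: Cs2CO3 (1.1 equiv), DMF, 40 °C
Reagents that add atoms: methyl 5-bromopentanoate (14), COC(=O)CCCCBr
Why: β-Keto ester C-alkylation (SN2): of the two acidic positions only C10 reacts usefully because C6 is neopentylic next to quaternary C8, and the bromide approaches the planar C10 enolate on the convex face of the cis-fused B/C bicycle, away from C11 and C14, which sets quaternary C10 (C1 cis to H-9, C20 ester on the C14 side).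

**Step 8**
Reactants: 15 dimethyl 4-(5-methoxy-5-oxopentyl)-9-methylidene-3-oxotricyclo[6.2.1.0(1,5)]undecane-2,4-dicarboxylate
Product: 17 dimethyl 4-(5-methoxy-5-oxopentyl)-9-methylidene-3-(trifluoromethanesulfonyloxy)tricyclo[6.2.1.0(1,5)]undec-2-ene-2,4-dicarboxylate, via sodium enolate 16 (not isolated)
Conditions: NaH, Et2O, 0 °C; then Tf2O, −78 → 0 °C
Reagents that add atoms: trifluoromethanesulfonic anhydride, O=S(=O)(OS(=O)(=O)C(F)(F)F)C(F)(F)F
Why: O-sulfonylation of a β-keto ester enolate (enol triflate formation); C10 is now quaternary, so the enolate forms only toward C6 and the C5=C6 enol triflate results regiospecifically.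

**Step 9**
Reactants: 17 dimethyl 4-(5-methoxy-5-oxopentyl)-9-methylidene-3-(trifluoromethanesulfonyloxy)tricyclo[6.2.1.0(1,5)]undec-2-ene-2,4-dicarboxylate
Product: 20 trimethyl 18-nor-ent-gibberella-5,16-diene-7,19,20-trioate (C4 epimers), via lithium ester enolate 18 (not isolated), via chlorozinc ester enolate 19 (not isolated)
Conditions: LDA (1.05 equiv), THF, −78 °C; ZnCl2 (1.2 equiv), −78 → 0 °C; then Pd2(dba)3 (5 mol %), P(t-Bu)3 (12 mol %), 25 → 50 °C; aq. NH4Cl
Reagents that add atoms: none
Why: Proposed new method: an intramolecular palladium-catalysed α-alkenylation of a zinc ester enolate by a fully substituted β-(methoxycarbonyl) enol triflate, in which zerovalent palladium inserts into the electron-poor C5–OTf bond, the chlorozinc enolate of the only enolisable ester (the pentanoate chain) transmetalates to a C-bound palladium enolate within a seven-membered palladacycle, and reductive elimination forges the C4–C5 bond and ring A, while the weakly basic zinc enolate does not undergo Dieckmann attack on the C20 ester; the closest known reaction type is the intermolecular palladium-catalysed α-arylation and α-alkenylation of zinc ester enolates (Reformatsky-type reagents) with aryl and alkenyl halides, which has not been shown for ring closure onto a tetrasubstituted enol triflate flanked by two quaternary carbons; C4 is left unassigned because it is re-enolised in step 10.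

**Step 10**
Reactants: 20 trimethyl 18-nor-ent-gibberella-5,16-diene-7,19,20-trioate
Product: 22 trimethyl ent-gibberella-5,16-diene-7,19,20-trioate, via potassium dienolate 21 (not isolated)
Conditions: KHMDS (1.1 equiv), THF, −78 °C; then MeI, −78 → −20 °C
Reagents that add atoms: iodomethane, CI
Why: Alkylation of a vinylogous malonate (glutaconate-type) dienolate: the doubly activated C4–H is removed, the anion delocalised over C4–C5–C6 is methylated at C4 (C6 is blocked by quaternary C8) on the face anti to the pseudo-axial C20 ester, which sets quaternary C4 with the methyl β and the C19 ester cis to C20.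

**Step 11**
Reactants: 22 trimethyl ent-gibberella-5,16-diene-7,19,20-trioate
Product: 24 trimethyl ent-gibberell-16-ene-7,19,20-trioate, via C6 epimer 23 (not isolated)
Conditions: SmI2 (4 equiv), HMPA, MeOH, THF, −20 → 0 °C; then NaOMe (0.3 equiv), MeOH, 50 °C
Reagents that add atoms: none
Why: Samarium diiodide conjugate reduction of the α,β-unsaturated ester (the isolated 16-ene is untouched): the β-carbon C5 is protonated along the axial direction anti to the two flanking axial esters on C4 and C10, giving 5β-H (trans A/B), and methoxide then equilibrates the only enolisable centre, C6, to the more stable 6β-ester trans to C4.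

**Step 12**
Reactants: 24 trimethyl ent-gibberell-16-ene-7,19,20-trioate
Product: 25 trimethyl 15-hydroxy-ent-gibberell-16-ene-7,19,20-trioate (hydroxyl exo)
Conditions: SeO2 (0.3 equiv), t-BuOOH (3 equiv), CH2Cl2, 0 → 25 °C; prompt chromatography on Et3N-deactivated silica
Reagents that add atoms: tert-butyl hydroperoxide, CC(C)(C)OO
Why: Selenium dioxide allylic oxidation (ene reaction then [2,3]-sigmatropic shift, Sharpless conditions) attacks the only allylic methylene, C15 (C13–H is a bridgehead), and delivers oxygen on the open exo face, so it fixes the position of the oxygen but gives the 15-epimer of the target series, which is corrected through the ketone in steps 13 and 14.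

**Step 13**
Reactants: 25 trimethyl 15-hydroxy-ent-gibberell-16-ene-7,19,20-trioate (hydroxyl exo)
Product: 26 trimethyl 15-oxo-ent-gibberell-16-ene-7,19,20-trioate
Conditions: Dess–Martin periodinane (1.3 equiv), CH2Cl2, 0 → 25 °C
Reagents that add atoms: none
Why: Dess–Martin oxidation of the secondary allylic alcohol gives the α-methylene ketone under non-nucleophilic conditions that leave the Michael-acceptor enone and the three esters alone; the C15 stereocentre is deliberately erased.

**Step 14**
Reactants: 26 trimethyl 15-oxo-ent-gibberell-16-ene-7,19,20-trioate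
Product: 27 trimethyl 15-hydroxy-ent-gibberell-16-ene-7,19,20-trioate (hydroxyl endo)
Conditions: NaBH4 (1.0 equiv), CeCl3·7H2O (1.1 equiv), MeOH, −78 °C
Reagents that add atoms: none
Why: Luche reduction: CeCl3 steers NaBH4 to 1,2-addition, and hydride enters C15 from the exo face of the bicyclo[3.2.1]octanone (the endo face lies under the bridge, against the C11 methylene and H-9), which puts the hydroxyl endo and so sets C15 as in the target.

**Step 15**
Reactants: 27 trimethyl 15-hydroxy-ent-gibberell-16-ene-7,19,20-trioate (hydroxyl endo)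
Product: 28 15-hydroxy-ent-gibberell-16-ene-7,19,20-trioic acid (hydroxyl endo; the target gibberellin)
Conditions: n-PrSLi (12 equiv), HMPA, 25 → 50 °C; then cold 1 M HCl to pH 3
Reagents that add atoms: none
Why: Nucleophilic ester demethylation (SN2 attack of thiolate at the O-methyl carbons) is used because the tertiary C19 and C20 esters resist saponification; no stereocentre is touched, and the endo 15-hydroxyl cannot reach the C7 carboxyl, so no lactone forms on acidification.

**Compound list**
1 | cyclohex-2-en-1-one | O=C1C=CCCC1 | starting material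
2 | methyl bromoacetate | COC(=O)CBr | starting material
3 | lithium cyclohexa-1,5-dien-1-olate | [Li+].[O-]C1=CCCC=C1 | intermediate
4 | methyl 2-(2-oxocyclohex-3-en-1-yl)acetate (racemic) | COC(=O)CC1CCC=CC1=O | intermediate
5 | potassium trifluoro(prop-1-en-2-yl)borate | [K+].C=C(C)[B-](F)(F)F | starting material
6 | methyl 2-[(1R,4R)-2-oxo-4-(prop-1-en-2-yl)cyclohexyl]acetate (cis epimer) | C=C(C)[C@@H]1CC[C@H](CC(=O)OC)C(=O)C1 | intermediate
7 | methyl 2-[(1S,4R)-2-oxo-4-(prop-1-en-2-yl)cyclohexyl]acetate (trans isomer) | C=C(C)[C@@H]1CC[C@@H](CC(=O)OC)C(=O)C1 | intermediate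
8 | dimethyl malonate | COC(=O)CC(=O)OC | starting material
9 | dimethyl 2-[(2S,5R)-2-(2-methoxy-2-oxoethyl)-5-(prop-1-en-2-yl)cyclohexylidene]propanedioate | C=C(C)[C@@H]1CC[C@@H](CC(=O)OC)C(=C(C(=O)OC)C(=O)OC)C1 | intermediate
10 | dimethyl 2-[(2S,5R)-5-(3-chloroprop-1-en-2-yl)-2-(2-methoxy-2-oxoethyl)cyclohexylidene]propanedioate | C=C(CCl)[C@@H]1CC[C@@H](CC(=O)OC)C(=C(C(=O)OC)C(=O)OC)C1 | intermediate
11 | allylzinc chloride derived from 10 (C–Cl replaced by C–ZnCl) | C=C(C[Zn]Cl)[C@@H]1CC[C@@H](CC(=O)OC)C(=C(C(=O)OC)C(=O)OC)C1 | intermediate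
12 | dimethyl 2-[(1R,2S,5R)-2-(2-methoxy-2-oxoethyl)-6-methylidenebicyclo[3.2.1]octan-1-yl]propanedioate | C=C1[C@@H]2CC[C@@H](CC(=O)OC)[C@@](C2)(C1)C(C(=O)OC)C(=O)OC | intermediate
13 | dimethyl 9-methylidene-3-oxotricyclo[6.2.1.0(1,5)]undecane-2,4-dicarboxylate (C6 and C10 epimeric or enolised) | C=C1[C@@H]2CC[C@H]3C(C(=O)OC)C(=O)C(C(=O)OC)[C@]3(C2)C1 | intermediate
14 | methyl 5-bromopentanoate | COC(=O)CCCCBr | starting material
15 | dimethyl 4-(5-methoxy-5-oxopentyl)-9-methylidene-3-oxotricyclo[6.2.1.0(1,5)]undecane-2,4-dicarboxylate (chain cis to H-9; C6 epimeric) | C=C1[C@@H]2CC[C@H]3[C@@](CCCCC(=O)OC)(C(=O)OC)C(=O)C(C(=O)OC)[C@]3(C2)C1 | intermediate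
16 | sodium enolate of 15 (C5–O−, C5=C6) | [Na+].C=C1[C@@H]2CC[C@H]3[C@@](CCCCC(=O)OC)(C(=O)OC)C([O-])=C(C(=O)OC)[C@]3(C2)C1 | intermediate
17 | dimethyl 4-(5-methoxy-5-oxopentyl)-9-methylidene-3-(trifluoromethanesulfonyloxy)tricyclo[6.2.1.0(1,5)]undec-2-ene-2,4-dicarboxylate | C=C1[C@@H]2CC[C@H]3[C@@](CCCCC(=O)OC)(C(=O)OC)C(OS(=O)(=O)C(F)(F)F)=C(C(=O)OC)[C@]3(C2)C1 | intermediate
18 | lithium ester enolate of 17 (chain carbon C4 deprotonated) | [Li+].C=C1[C@@H]2CC[C@H]3[C@@](CCCC=C([O-])OC)(C(=O)OC)C(OS(=O)(=O)C(F)(F)F)=C(C(=O)OC)[C@]3(C2)C1 | intermediate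
19 | chlorozinc ester enolate of 17 | C=C1[C@@H]2CC[C@H]3[C@@](CCCC=C(O[Zn]Cl)OC)(C(=O)OC)C(OS(=O)(=O)C(F)(F)F)=C(C(=O)OC)[C@]3(C2)C1 | intermediate
20 | trimethyl 18-nor-ent-gibberella-5,16-diene-7,19,20-trioate (C4 epimers) | C=C1[C@@H]2CC[C@H]3[C@]4(C(=O)OC)CCCC(C(=O)OC)C4=C(C(=O)OC)[C@]3(C2)C1 | intermediate
21 | potassium dienolate of 20 (C4 deprotonated) | [K+].C=C1[C@@H]2CC[C@H]3[C@]4(C(=O)OC)CCCC(=C([O-])OC)C4=C(C(=O)OC)[C@]3(C2)C1 | intermediate
22 | trimethyl ent-gibberella-5,16-diene-7,19,20-trioate | C=C1[C@@H]2CC[C@H]3[C@]4(C(=O)OC)CCC[C@@](C)(C(=O)OC)C4=C(C(=O)OC)[C@]3(C2)C1 | intermediate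
23 | C6 epimer of trimethyl ent-gibberell-16-ene-7,19,20-trioate (C7 ester α) | C=C1[C@@H]2CC[C@H]3[C@]4(C(=O)OC)CCC[C@@](C)(C(=O)OC)[C@H]4[C@@H](C(=O)OC)[C@]3(C2)C1 | intermediate
24 | trimethyl ent-gibberell-16-ene-7,19,20-trioate | C=C1[C@@H]2CC[C@H]3[C@]4(C(=O)OC)CCC[C@@](C)(C(=O)OC)[C@H]4[C@H](C(=O)OC)[C@]3(C2)C1 | intermediate
25 | trimethyl 15-hydroxy-ent-gibberell-16-ene-7,19,20-trioate (hydroxyl exo) | C=C1[C@@H]2CC[C@H]3[C@]4(C(=O)OC)CCC[C@@](C)(C(=O)OC)[C@H]4[C@H](C(=O)OC)[C@]3(C2)[C@H]1O | intermediate
26 | trimethyl 15-oxo-ent-gibberell-16-ene-7,19,20-trioate | C=C1[C@@H]2CC[C@H]3[C@]4(C(=O)OC)CCC[C@@](C)(C(=O)OC)[C@H]4[C@H](C(=O)OC)[C@]3(C2)C1=O | intermediate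
27 | trimethyl 15-hydroxy-ent-gibberell-16-ene-7,19,20-trioate (hydroxyl endo) | C=C1[C@@H]2CC[C@H]3[C@]4(C(=O)OC)CCC[C@@](C)(C(=O)OC)[C@H]4[C@H](C(=O)OC)[C@]3(C2)[C@@H]1O | intermediate
28 | 15-hydroxy-ent-gibberell-16-ene-7,19,20-trioic acid (hydroxyl endo; the target gibberellin) | C=C1[C@@H]2CC[C@H]3[C@]4(C(=O)O)CCC[C@@](C)(C(=O)O)[C@H]4[C@H](C(=O)O)[C@]3(C2)[C@@H]1O | target

**Step count and risks**
Total step count: 15. Longest linear sequence: 15 steps (1 → 28); every other input is a commercial building block.

The three steps most likely to fail: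

Step 5 (ring D closure with formation of quaternary C8). The allylzinc may be protonated back to 9, or the alkylidene malonate may be reduced, before the bridged ring closes. The fallback sets out from 10 and comes back at 12. Palladium-catalysed silylation of the allylic chloride (Me3SiSiMe3, Pd2(dba)3, LiCl, DMF, 80 °C) gives the allylsilane F1. TiCl4 in CH2Cl2 at −78 °C then triggers an intramolecular Hosomi–Sakurai conjugate allylation of the alkylidene malonate, which closes ring D through an open transition state and gives 12 after aqueous work-up.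

Step 9 (the proposed new ring A closure). Oxidative addition or reductive elimination at the congested C5 may be too slow, so that the zinc enolate is only protonated on work-up and 17 is returned. The fallback uses known chemistry, sets out from 17 and comes back at 22, so it also replaces step 10.
- The chain ester is enolised with LDA at −78 °C and trapped with dimethylmethylideneammonium iodide to give the β-(dimethylamino)methyl ester F2.
- Methylation at nitrogen with MeI gives the ammonium iodide F3, and elimination with DBU gives the 2-methylidene ester F4.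
- A reductive Heck cyclisation (Pd(OAc)2, PPh3, HCO2Na, Et4NCl, DMF, 80 °C) then closes ring A. The alkenylpalladium formed from the triflate adds 6-exo to the 1,1-disubstituted alkene. The resulting neopentyl palladium species has no β-hydrogen and is reduced by formate to the C18 methyl group, giving 22 directly.
- The C4 configuration is then decided in the insertion step and is not certain.

Step 11 (conjugate reduction of the hindered, probably twisted enoate, and the C5 face). If SmI2 does not reduce it or protonates C5 from the wrong side, the fallback sets out from 22 and comes back at 24. Selective ozonolysis of the electron-rich exocyclic alkene (O3, CH2Cl2–MeOH, −78 °C, indicator end-point; Me2S) gives the 16-oxo-17-nor enoate F5. Heterogeneous syn-hydrogenation of the only remaining C=C (H2 80 bar, Rh/Al2O3 or Pd/C, EtOAc–AcOH), then NaOMe/MeOH equilibration at C6, gives the saturated norketone triester F6. Wittig methylenation (Ph3P=CH2, THF) restores the 16-ene and gives 24. The hydrogenation face is itself not certain.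

**Further compounds**
F1 | step 5 | dimethyl 2-[(2S,5R)-2-(2-methoxy-2-oxoethyl)-5-[3-(trimethylsilyl)prop-1-en-2-yl]cyclohexylidene]propanedioate | C=C(C[Si](C)(C)C)[C@@H]1CC[C@@H](CC(=O)OC)C(=C(C(=O)OC)C(=O)OC)C1
F2 | step 9 | dimethyl 4-{4-[(dimethylamino)methyl]-5-methoxy-5-oxopentyl}-9-methylidene-3-(trifluoromethanesulfonyloxy)tricyclo[6.2.1.0(1,5)]undec-2-ene-2,4-dicarboxylate (C4 epimers) | C=C1[C@@H]2CC[C@H]3[C@@](CCCC(CN(C)C)C(=O)OC)(C(=O)OC)C(OS(=O)(=O)C(F)(F)F)=C(C(=O)OC)[C@]3(C2)C1
F3 | step 9 | N-methyl ammonium iodide of the β-(dimethylamino)methyl ester (trimethylammoniomethyl group on chain carbon C4) | [I-].C=C1[C@@H]2CC[C@H]3[C@@](CCCC(C[N+](C)(C)C)C(=O)OC)(C(=O)OC)C(OS(=O)(=O)C(F)(F)F)=C(C(=O)OC)[C@]3(C2)C1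
F4 | step 9 | dimethyl 4-(5-methoxy-4-methylidene-5-oxopentyl)-9-methylidene-3-(trifluoromethanesulfonyloxy)tricyclo[6.2.1.0(1,5)]undec-2-ene-2,4-dicarboxylate | C=C1[C@@H]2CC[C@H]3[C@@](CCCC(=C)C(=O)OC)(C(=O)OC)C(OS(=O)(=O)C(F)(F)F)=C(C(=O)OC)[C@]3(C2)C1
F5 | step 11 | trimethyl 16-oxo-17-nor-ent-gibberell-5-ene-7,19,20-trioate | O=C1[C@@H]2CC[C@H]3[C@]4(C(=O)OC)CCC[C@@](C)(C(=O)OC)C4=C(C(=O)OC)[C@]3(C2)C1
F6 | step 11 | trimethyl 16-oxo-17-nor-ent-gibberellane-7,19,20-trioate | O=C1[C@@H]2CC[C@H]3[C@]4(C(=O)OC)CCC[C@@](C)(C(=O)OC)[C@H]4[C@H](C(=O)OC)[C@]3(C2)C1
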